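The ratio to watch is the target the solution can hold, set against the solid substrate you charged.

    dissolved substrate + reagent ⇌ target (K1 = 34 L mol⁻¹, k1 = 1.7 L mol⁻¹ h⁻¹)
    solid substrate ⇌ dissolved substrate, rate k2*(cs2 - [dissolved substrate]) while solid is left; crystals form when [dissolved substrate] > cs2 (cs2 = 22 mM, k2 = 0.16 h⁻¹)
    solid product ⇌ target, rate k3*(cs3 - [target]) while solid is left; crystals form when [target] > cs3 (cs3 = 0.19 M, k3 = 2.5 h⁻¹)
    gas ⇌ reagent, rate k4*(csat - [reagent]) (k4 = 18 h⁻¹, csat = 51 mM)

solid substrate 0.50 M; gas 51 mM (held); time 15 d

- part of the solid substrate that has turned into other species by 15 d (what has only dissolved does not count)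
- the target standing at 15 d, as a percentage of the solid substrate charged
- amount of target if the flask were left three thousand times as long, in percent of the solid substrate charged

Start with the balance of reagent. The gas supplies it in proportion to the gap below saturation, and the reaction removes it. Reagent starts at zero, so the gap starts as the whole of 51 mM and closes with a time constant of about 0.0556 h. After that brief filling the gap stays at most 0.208% of 51 mM, because the transfer at 18 h⁻¹ is far faster than the pseudo-first-order uptake of reagent at 0.0374 h⁻¹.

Dissolved substrate climbs to 22 mM from below and reagent to 51 mM, so target cannot pass the saturation ceiling c*, the equilibrium constant times those two concentrations: 38.1 mM. This is less than the 0.19 M where crystals form, so no solid product appears. The 60.1 mM drawn from the solid is less than the 0.50 M charged, so solid remains. Divided by the charge, c* bounds conversion from above at 7.63%.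

For the bound from below, take the lag τ: the equilibrium constant over the rate constant, plus the inverse dissolution coefficient counted one plus 1.73 times, since the solid feeds target as well as dissolved substrate. That gives 37.1 h. In 15 d there are 9.70 lags, and the gap exp(−t/τ) is 0.00611% of c*. The bracket closes, so I expect target at 7.63% and, after the long wait, 7.63%.

The forecast gives 7.63%, 7.63% and 7.63%, inside that bracket, and holds that “the conversion, the yield and the long-time value all coincide”.

The flask gives 7.63%, 7.63% and 7.63%, with solid product at 0% at 15.0 d. Now take the neighbouring flask, with 2.0 M of solid substrate and the same time. Neither c* nor τ contains the charge, and the 60.1 mM drawn is again less than the charge, so the reckoning gives 1.91% of that larger charge. The neighbouring flask gives 1.91% conversion and 1.91% target, with 97.0% still solid at 15.0 d.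

(The constants were set for the occasion; the flask was simulated.)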